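Target comes slowly in these runs: winter needs 2.50 min to read 10.2 % of the starting material charged, and at 4.00 min it reads 10.4 %. The flask asked about is dawn's recipe with less solid.

| flask | starting material | partner | second reagent | solid third reagent | remark | time |
|---|---|---|---|---|---|---|
| winter | 0.35 M | 0.75 M | 0.50 M | 0.625 M | run made earlier |  |
| autumn | 0.55 M | 0.75 M | 0.50 M | 0.625 M | run made earlier |  |
| dawn | 0.25 M | 0.75 M | 0.50 M | 1.2 M | run made earlier |  |
| flask | 0.25 M | 0.750 M | 0.500 M | 0.625 M |  | 3.0 min |

- winter (time / min: target / %): 0.833: 3.4; 2.00: 9.5; 2.50: 10.2; 4.00: 10.4
- autumn (time / min: target / %): 0.417: 1.0; 1.33: 3.9; 2.50: 9.3; 4.00: 8.6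
- dawn (time / min: target / %): 0.250: 0.8; 0.667: 3.8; 1.50: 7.3; 4.00: 10.8

(scatter of a reading: 1 percentage point)

- at the start none of the solid third reagent is in solution

- Tuesday's: doubling the amount of second reagent, all else as stated
- Friday's: doubling the dissolution coefficient of the solid third reagent, all else as stated
- Thursday's: doubling the amount of partner, all else as stated
- Wednesday's: doubling the solubility of the solid third reagent, all else as stated

1. target at 3.0 min, in percent of the starting material charged
2. the change that raises the amount of target at 3.0 min, in percent of the starting material charged most ("none" if none brings more than 2 percentage points) (Tuesday's / Friday's / Thursday's / Wednesday's / none)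
3. amount of target at 3.0 min, in percent of the starting material charged, after Thursday's

One pair of readings looks wrong at first. Dawn holds nearly twice the solid third reagent of winter, yet it reads 10.8 % against 10.4 %. But the two runs also differ in starting material, so I separate the charges with a yield order, a name of my own: the logarithm of the ratio of two target shares over the logarithm of the ratio of two charges, with the other charges equal. Winter and autumn differ in c(starting material) and give −0.420, a rough reading given the scatter of 1 percentage point. Carried from winter to 0.25 M, this order gives 12.0 %. Dawn reads less than that, so the extra solid shows no gain. I therefore expect the flask a little under dawn's 10.8 % at 3.0 min, since dawn is still rising between 1.50 min and 4.00 min. Partner stands at 0.75 M and second reagent at 0.50 M in winter, autumn and dawn alike, so the readings give no yield order for either.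

The forecast gives 10.2 %, picks Thursday's and puts that change at 16 %, reasoning: “If the partner captures that species, doubling it should raise the yield substantially”.

The flask gives 10.1 %.

    starting material + partner → intermediate A (k = 0.0200 /M/s)
    second reagent + intermediate A → intermediate B (k = 0.0160 /M/s)
    third reagent + intermediate B → target (k = 2.00 /M/s)
    starting material + second reagent → side product A (k = 0.00820 /M/s)
    solid third reagent ⇌ third reagent, rate k5*(cs5 - [third reagent]) while solid is left; crystals form when [third reagent] > cs5 (solubility = 0.230 M, k = 0.0510 /s)
    intermediate A → side product B (k = 0.0440 /s)

Of the changes, Tuesday's brings the most, 5.2 points, while Thursday's brings 2.4 points and ends at 12.5 %. At 3.00 min, side product B holds 61.2 % of the starting material charged in this flask. Against this flask, the neighbouring flask with 1.2 M of second reagent gives a yield order in second reagent of 0.566, positive where the −0.420 read for starting material is negative, and target there reaches 16.6 %.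

(The earlier runs and the new flask are simulated with constants of no real substance; scatter was added.)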